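## Retrosynthetic overview

1. The target is unmasked last by hydrogenolysis of a pentadeca-O-benzyl ether; all fifteen phenols travel as benzyl ethers.
2. Both tetrahydrofuran rings are closed together, in one pot, from an acyclic bis(1,4-diketone) carried on the flavan: twofold enolate aldol with 4-benzyloxybenzaldehyde (C4–C5), lactolisation (O–C2), ionic hydrogenation (C2–H).
3. The bis(1,4-diketone) comes from a twofold Friedel–Crafts homo-Michael ring opening of an enantiopure trans-2,3-diaroyl-1-arylcyclopropane by C6 and C8 of tri-O-benzyl-(+)-afzelechin (Cα set with inversion, C3 retained).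
4. The cyclopropane comes from a chalcone and an α-bromo ketone by asymmetric ammonium-ylide cyclopropanation; both partners derive from 2',4'-dihydroxyacetophenone and 4-benzyloxybenzaldehyde.
5. Ring order: cyclopropane (made, then opened); flavan rings A, B and C bought intact; the two tetrahydrofuran rings last and simultaneously.

Assumption: (+)-afzelechin, (2R,3S), is bought as the enantiopure natural product; everything else is a bulk chemical.

Locants: in each arm Cα is the diarylmethine carbon bonded to ring A of the flavan. C2 (2,4-dioxygenated aryl), C3 (bears Cα), C4 (aroyl) and C5 (4-oxygenated aryl) are the tetrahydrofuran carbons. Both arms of the target are (αS,2R,3S,4S,5S): 2,3-cis, 3,4-trans, 4,5-trans.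

## Route

Step 1
Reactants: 1 2',4'-dihydroxyacetophenone
Product: 2 2',4'-bis(benzyloxy)acetophenone
Conditions: BnBr (2.5 equiv), K2CO3, DMF, 80 °C
Reagents that add atoms: benzyl bromide BrCc1ccccc1
Why: Williamson ether synthesis, with heating in DMF so that the hydrogen-bonded 2'-OH is alkylated as well; no stereocentre is involved.

Step 2
Reactants: 2 2',4'-bis(benzyloxy)acetophenone
Product: 3 2-bromo-1-[2,4-bis(benzyloxy)phenyl]ethan-1-one
Conditions: CuBr2 (2.0 equiv), EtOAc/CHCl3, reflux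
Reagents that add atoms: copper dibromide Br[Cu]Br
Why: α-bromination of an aryl methyl ketone through its copper-bound enol, which is selective for the side chain over the electron-rich ring; no stereocentre is involved.

Step 3
Reactants: 2 2',4'-bis(benzyloxy)acetophenone; 4 4-(benzyloxy)benzaldehyde
Product: 5 (E)-1-[2,4-bis(benzyloxy)phenyl]-3-[4-(benzyloxy)phenyl]prop-2-en-1-one
Conditions: KOH, EtOH/THF, rt
Reagents that add atoms: none
Why: Claisen–Schmidt aldol condensation, whose E1cB dehydration gives only the E-enone.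

Step 4
Reactants: 3 2-bromo-1-[2,4-bis(benzyloxy)phenyl]ethan-1-one; 5 (E)-chalcone
Product: 6 (1S,2S)-trans-1,2-bis[2,4-bis(benzyloxy)benzoyl]-3-[4-(benzyloxy)phenyl]cyclopropane
Conditions: 9-O-methylquinine or 9-O-methylquinidine (20 mol%, the pseudoenantiomer that gives the 1S,2S cyclopropane), Cs2CO3, MeCN, 60 °C; recrystallise
Reagents that add atoms: none
Why: Proposed new method: the quinuclidine nitrogen is alkylated by 3, Cs2CO3 forms the chiral ammonium ylide, this adds through one face to the β-carbon of 5, and the resulting enolate closes by 3-exo-tet displacement of the amine (Michael-initiated ring closure) to the favoured trans-diaroyl cyclopropane, so the ylide carbon fixes both stereocentres as (1S,2S); the closest known reaction is the cinchona-alkaloid-catalysed enantioselective ammonium-ylide cyclopropanation of α-bromo ketones with enones and acrylates.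

Step 5
Reactants: 7 (+)-afzelechin
Product: 8 5,7,4'-tri-O-benzyl-(+)-afzelechin
Conditions: BnBr (3.3 equiv), K2CO3, DMF, 0 °C → rt
Reagents that add atoms: benzyl bromide BrCc1ccccc1
Why: chemoselective Williamson O-benzylation of the three phenols, the secondary 3-OH not being deprotonated by K2CO3; C2 and C3 of the flavan are untouched.

Step 6
Reactants: 8 5,7,4'-tri-O-benzyl-(+)-afzelechin; 6 (1S,2S)-cyclopropane (2.4 equiv)
Product: 9 bis(1,4-diketone), 6,8-bis[(1S,2R)-1-(4-benzyloxyphenyl)-2-(2,4-bis(benzyloxy)benzoyl)-4-(2,4-bis(benzyloxy)phenyl)-4-oxobutyl]-5,7,4'-tri-O-benzyl-(+)-afzelechin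
Conditions: Sc(OTf)3 (20 mol%), 4 Å MS, CH2Cl2, −20 → 0 °C
Reagents that add atoms: none
Why: Proposed new method: Sc(OTf)3 chelates an aroyl oxygen and its ortho-benzyloxy group, and the trialkoxyarene carbons C6 and C8 of 8 attack the aryl-bearing cyclopropane carbon from the rear of the bond to the aroyl carbon that is cis to that aryl group (the only SN2-like pathway that relieves the cis aryl/aroyl eclipsing), so each Cα is formed with inversion as (S), the retained aroyl-bearing centre becomes C3 with the geometry of the target, and the expelled enolate is protonated to the CH2 of the 1,4-diketone; the closest known reaction is the Lewis-acid-catalysed Friedel–Crafts homo-Michael ring opening of 2-aryl donor–acceptor cyclopropanes by electron-rich arenes, which runs with inversion at the donor carbon.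

Step 7
Reactants: 9 bis(1,4-diketone); 4 4-(benzyloxy)benzaldehyde (2.5 equiv)
Product: 11 pentadeca-O-benzyl ether of the target, via bis-lactol 10 (not isolated)
Conditions: LiN(SiMe3)2 (3.1 equiv), THF, −78 °C; 4, −78 °C; then CH2Cl2, Et3SiH (10 equiv), CF3CO2H (30 equiv), −78 → −20 °C
Reagents that add atoms: none
Why: kinetic deprotonation of the two unhindered CH2 groups gives Z lithium enolates whose Zimmerman–Traxler aldol addition to 4 takes place on the enolate face anti to the bulky diarylmethyl group on C3 (1,3-allylic strain control) to give the syn aldolates (C4 S, C5 S), these close onto the neighbouring C2 ketones as five-membered lactolates, and acid-promoted ionic hydrogenation of the derived 2-aryl oxocarbenium ions delivers hydride anti to the C3 and C5 substituents (C2 R, 2,3-cis), so both tetrahydrofuran rings and six stereocentres arise in one pot by a directed aldol/lactolisation/reductive etherification cascade.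

Step 8
Reactants: 11 pentadeca-O-benzyl ether of the target
Product: 12 CNP0225367.3 (target)
Conditions: H2 (1 atm), Pd(OH)2/C, THF/MeOH, rt, stopped at full conversion
Reagents that add atoms: none
Why: hydrogenolysis of fifteen aryl benzyl ethers, which cleave far faster than the dialkyl-type benzylic C–O bonds of the tetrahydrofuran and flavan rings or the hydrogen-bonded aryl ketones; no stereocentre is touched.

## Compound list

1 | 2',4'-dihydroxyacetophenone | CC(=O)c1ccc(O)cc1O | starting material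
2 | 2',4'-bis(benzyloxy)acetophenone | CC(=O)c1ccc(OCc2ccccc2)cc1OCc1ccccc1 | intermediate
3 | 2-bromo-1-[2,4-bis(benzyloxy)phenyl]ethan-1-one | BrCC(=O)c1ccc(OCc2ccccc2)cc1OCc1ccccc1 | intermediate
4 | 4-(benzyloxy)benzaldehyde | O=Cc1ccc(OCc2ccccc2)cc1 | starting material
5 | (E)-1-[2,4-bis(benzyloxy)phenyl]-3-[4-(benzyloxy)phenyl]prop-2-en-1-one | O=C(/C=C/c1ccc(OCc2ccccc2)cc1)c1ccc(OCc2ccccc2)cc1OCc1ccccc1 | intermediate
6 | (1S,2S)-trans-1,2-bis[2,4-bis(benzyloxy)benzoyl]-3-[4-(benzyloxy)phenyl]cyclopropane | O=C(c1ccc(OCc2ccccc2)cc1OCc1ccccc1)[C@@H]1[C@@H](C(=O)c2ccc(OCc3ccccc3)cc2OCc2ccccc2)C1c1ccc(OCc2ccccc2)cc1 | intermediate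
7 | (+)-afzelechin, (2R,3S)-2-(4-hydroxyphenyl)chromane-3,5,7-triol | Oc1cc(O)c2c(c1)O[C@H](c1ccc(O)cc1)[C@@H](O)C2 | starting material
8 | 5,7,4'-tri-O-benzyl-(+)-afzelechin (3-OH free) | c1ccccc1COc1cc(OCc3ccccc3)c2c(c1)O[C@H](c1ccc(OCc3ccccc3)cc1)[C@@H](O)C2 | intermediate
9 | bis(1,4-diketone): 6,8-bis[(1S,2R)-1-(4-benzyloxyphenyl)-2-(2,4-bis(benzyloxy)benzoyl)-4-(2,4-bis(benzyloxy)phenyl)-4-oxobutyl]-5,7,4'-tri-O-benzyl-(+)-afzelechin (αS and target C3 geometry in both arms) | O=C(c4ccc(OCc5ccccc5)cc4OCc4ccccc4)C[C@H]([C@@H](c4ccc(OCc5ccccc5)cc4)c2c(OCc4ccccc4)c3c(c([C@H](c4ccc(OCc5ccccc5)cc4)[C@H](C(=O)c4ccc(OCc5ccccc5)cc4OCc4ccccc4)CC(=O)c4ccc(OCc5ccccc5)cc4OCc4ccccc4)c2OCc2ccccc2)O[C@H](c2ccc(OCc4ccccc4)cc2)[C@@H](O)C3)C(=O)c2ccc(OCc3ccccc3)cc2OCc2ccccc2 | intermediate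
10 | bis-lactol: each arm a 2-hydroxy-2-aryl-tetrahydrofuran (hemiketal carbon as anomer mixture; Cα, C3, C4, C5 as in the target), all phenols benzylated | O=C(c5ccc(OCc6ccccc6)cc5OCc5ccccc5)[C@H]1[C@H]([C@@H](c5ccc(OCc6ccccc6)cc5)c2c(OCc5ccccc5)c3c(c([C@H](c5ccc(OCc6ccccc6)cc5)[C@H]4[C@H](C(=O)c5ccc(OCc6ccccc6)cc5OCc5ccccc5)[C@@H](c5ccc(OCc6ccccc6)cc5)OC4(O)c4ccc(OCc5ccccc5)cc4OCc4ccccc4)c2OCc2ccccc2)O[C@H](c2ccc(OCc4ccccc4)cc2)[C@@H](O)C3)C(O)(c2ccc(OCc3ccccc3)cc2OCc2ccccc2)O[C@@H]1c1ccc(OCc2ccccc2)cc1 | intermediate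
11 | pentadeca-O-benzyl ether of the target (arms αS,2R,3S,4S,5S; flavan 2R,3S; 3-OH free) | O=C(c5ccc(OCc6ccccc6)cc5OCc5ccccc5)[C@H]1[C@H]([C@@H](c5ccc(OCc6ccccc6)cc5)c2c(OCc5ccccc5)c3c(c([C@H](c5ccc(OCc6ccccc6)cc5)[C@H]4[C@H](C(=O)c5ccc(OCc6ccccc6)cc5OCc5ccccc5)[C@@H](c5ccc(OCc6ccccc6)cc5)O[C@H]4c4ccc(OCc5ccccc5)cc4OCc4ccccc4)c2OCc2ccccc2)O[C@H](c2ccc(OCc4ccccc4)cc2)[C@@H](O)C3)[C@H](c2ccc(OCc3ccccc3)cc2OCc2ccccc2)O[C@@H]1c1ccc(OCc2ccccc2)cc1 | intermediate
12 | CNP0225367.3 | O=C(c1ccc(O)cc1O)[C@H]1[C@H]([C@@H](c2ccc(O)cc2)c2c(O)c3c(c([C@H](c4ccc(O)cc4)[C@H]4[C@H](C(=O)c5ccc(O)cc5O)[C@@H](c5ccc(O)cc5)O[C@H]4c4ccc(O)cc4O)c2O)O[C@H](c2ccc(O)cc2)[C@@H](O)C3)[C@H](c2ccc(O)cc2O)O[C@@H]1c1ccc(O)cc1 | target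

## Count and risks

Total steps: 8. Longest linear sequence: 6 (steps 1, 2 or 3, 4, 6, 7, 8).

**Step 4** may give low enantiomeric excess, because β-aryl enones are poor partners for catalytic chiral ammonium ylides.

**Step 6** may break the wrong cyclopropane bond (which would give the Cα epimer), may lose stereospecificity through an open benzylic cation, or may stall at the hindered second position of ring A. The fallback sets out from 2 and 5 and comes back at 9.
- Ketone 2 is C-acylated with diallyl carbonate (NaH, THF) to allyl 3-[2,4-bis(benzyloxy)phenyl]-3-oxopropanoate F1, and NBS gives allyl 2-bromo-3-[2,4-bis(benzyloxy)phenyl]-3-oxopropanoate F2.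
- Michael-initiated ring closure of F2 onto chalcone 5 under a cinchona-derived quaternary ammonium phase-transfer catalyst (K2CO3, toluene) gives allyl (2S,3R)-1,2-bis[2,4-bis(benzyloxy)benzoyl]-3-[4-(benzyloxy)phenyl]cyclopropane-1-carboxylate F3.
- In F3 the far more stabilised β-keto ester enolate dictates which bond breaks, so ring opening by 8 under a milder Lewis acid (MgI2 or Sc(OTf)3, CH2Cl2, −40 °C) has no regiochemical choice and gives the bis(β-keto allyl ester) F4.
- Pd(PPh3)4 (zerovalent palladium) with morpholine removes the allyl groups with decarboxylation and returns 9.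

**Step 7** may suffer from poor enolate face or syn/anti control, retro-aldol, or over-reduction in the one-pot reduction. The fallback sets out from 9 and comes back at 10, and from there at 11.
- 9 is converted (LiN(SiMe3)2, Me3SiCl, THF, −78 °C) into the isolated bis(Z-trimethylsilyl enol ether), silylated also at the flavan 3-OH, F5.
- An open-transition-state Mukaiyama aldol addition of F5 to 4 (BF3·OEt2, CH2Cl2, −78 °C) and aqueous work-up give bis-lactol 10.
- 10 is purified and reduced in a separate operation (Et3SiH, BF3·OEt2, CH2Cl2, −78 °C) to 11.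
- A wrong C4 epimer can be corrected at 11 with DBU, because the aroyl group prefers to be trans to both ring neighbours.

Further compounds

F1 | step 6 | allyl 3-[2,4-bis(benzyloxy)phenyl]-3-oxopropanoate | C=CCOC(=O)CC(=O)c1ccc(OCc2ccccc2)cc1OCc1ccccc1
F2 | step 6 | allyl 2-bromo-3-[2,4-bis(benzyloxy)phenyl]-3-oxopropanoate | C=CCOC(=O)C(Br)C(=O)c1ccc(OCc2ccccc2)cc1OCc1ccccc1
F3 | step 6 | allyl (2S,3R)-1,2-bis[2,4-bis(benzyloxy)benzoyl]-3-[4-(benzyloxy)phenyl]cyclopropane-1-carboxylate (C1 either configuration) | O=C(c1ccc(OCc2ccccc2)cc1OCc1ccccc1)[C@H]1[C@H](c2ccc(OCc3ccccc3)cc2)C1(C(=O)c1ccc(OCc2ccccc2)cc1OCc1ccccc1)C(=O)OCC=C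
F4 | step 6 | bis(β-keto allyl ester): compound 9 carrying an allyloxycarbonyl group on the CH2 carbon of each arm (epimer mixture at that carbon) | O=C(c4ccc(OCc5ccccc5)cc4OCc4ccccc4)C(C(=O)OCC=C)[C@H]([C@@H](c4ccc(OCc5ccccc5)cc4)c2c(OCc4ccccc4)c3c(c([C@H](c4ccc(OCc5ccccc5)cc4)[C@H](C(=O)c4ccc(OCc5ccccc5)cc4OCc4ccccc4)C(C(=O)OCC=C)C(=O)c4ccc(OCc5ccccc5)cc4OCc4ccccc4)c2OCc2ccccc2)O[C@H](c2ccc(OCc4ccccc4)cc2)[C@@H](O)C3)C(=O)c2ccc(OCc3ccccc3)cc2OCc2ccccc2
F5 | step 7 | bis(Z-trimethylsilyl enol ether) of 9 at the two CH2–CO units, with the flavan 3-OH as its trimethylsilyl ether | C[Si](C)(C)O/C(c4ccc(OCc5ccccc5)cc4OCc4ccccc4)=C\[C@H]([C@@H](c4ccc(OCc5ccccc5)cc4)c2c(OCc4ccccc4)c3c(c([C@H](c4ccc(OCc5ccccc5)cc4)[C@H](C(=O)c4ccc(OCc5ccccc5)cc4OCc4ccccc4)/C=C(\O[Si](C)(C)C)c4ccc(OCc5ccccc5)cc4OCc4ccccc4)c2OCc2ccccc2)O[C@H](c2ccc(OCc4ccccc4)cc2)[C@@H](O[Si](C)(C)C)C3)C(=O)c2ccc(OCc3ccccc3)cc2OCc2ccccc2
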